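The numbers in the tables are simulated on assumed constants.

The question is when, within the time allowed, this flask holds most target, and how much target that is.

| setting | south-west | south-east | flask |
|---|---|---|---|
| solid substrate | 0.050 M | 0.050 M | 0.050 M |
| partner | 0.65 equiv | 0.98 equiv | 1.30 equiv |
| protic impurity | 2.5 mM | 2.5 mM | 2.50 mM |
| remark | run made earlier | run made earlier |  |
| time |  |  | 3.0 min |

1. the moment within 3.0 min at which there is most target
2. the amount of target, in percent of the solid substrate charged, at that time

- given per volume of solution although it is solid: solid substrate
- at the start none of the solid substrate is in solution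

- south-west (time / s: target / %, solid substrate / %): 50.0: 22.2, 35.4; 60.0: 24.5, 31.0; 80.0: 30.4, 24.0; 90.0: 32.1, 18.5; 120: 35.5, 13.0
- south-east (time / s: target / %, solid substrate / %): 50.0: 32.3, 24.4; 60.0: 39.1, 15.7; 80.0: 46.6, 7.9; 90.0: 49.3, 2.1; 120: 59.3, 0.8

(each reading ± 1 percentage point)

Read the two tables along their 90.0 s row. The south-west run has made 32.1% of target from 0.65 equiv of partner, and the south-east run 49.3% from 0.98 equiv. Counting one partner used per target made, these readings give c_partner an apparent half-life of 91.6 s in the south-west run and 89.2 s in the south-east run. The solid column in that row differs strongly, 18.5% against 2.1%. So, in these two runs up to that row, the rate reads as pseudo-first-order in c_partner, as if the solid held c_dissolved substrate steady.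

My own reckoning carries one number, the partner half-life over solid, 90.4 s. With 1.30 equiv of partner it gives 64.8% of target at 90.0 s. The south-east run has 2.1% of solid left at that time, so the readings give the rule little ground beyond it. Run on to 3.0 min, it gives 97.3%, a figure that supposes the same half-life after the solid has gone. I therefore expect the peak at the time limit, between these two figures.

The forecast gives 75% at 2.8 min, between those figures. Its reasoning says: “The maximum is late and shallow, possibly at the window's end”.

The flask gives 82.7% at 3.00 min.

    dissolved substrate + partner → target (k = 0.970 /M/s)
    partner ⇌ dormant form (K = 0.740, k = 0.0510 /s)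
    solid substrate + target → side product (k = 0.150 /M/s)
    solid substrate ⇌ dissolved substrate, rate k4*(cs4 - [dissolved substrate]) while solid is left; crystals form when [dissolved substrate] > cs4 (solubility = 17.0 mM, k = 0.620 /s)
    solid substrate + protic impurity → quenched substrate (k = 5.90 /M/s)

At 1.50 min the flask holds 0% of solid substrate but 22.0% of dissolved substrate, and target climbs from 67.2% then to 82.7% at 3.00 min. The half-life of 90.4 s gave 64.8% for 1.50 min, against the flask's 67.2%.

With 0.330 equiv of partner, the same half-life gives 24.7% of target at 3.0 min. That neighbour flask ends with 19.5% of target and 27.5% of solid substrate still present.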